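**Assumption:** the target (C22H22O6) has no stereocentre, and its only acyclic C=C carries two identical methyl groups. It is therefore achiral and needs no enantiocontrol. The stereocentres of the transient compounds 5 and 7 are racemic and are erased within the same step.

## Retrosynthetic overview
1. Flavonol 8 ⇒ 2'-hydroxychalcone 6 by oxidative cyclisation, forming the O1–C2 bond, the C3–OH group and the C2=C3 bond. Pyranone ring C is the only ring built, and it is built last.
2. Chalcone 6 ⇒ methyl ketone 3 + 3,4-dimethoxybenzaldehyde 4 by an intermolecular Claisen–Schmidt aldol condensation. This is the key C–C bond (future C2–C3).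
3. Ketone 3 ⇒ 2,4-dihydroxyacetophenone 1 + prenyl bromide 2 by regioselective 4-O-alkylation.
4. Rings A and B are purchased. The base-stable but acid-sensitive prenyl ether goes on first, and all later steps are run in base.

## Route

**Step 1**
Reactants: 1 2,4-dihydroxyacetophenone; 2 prenyl bromide (1-bromo-3-methylbut-2-ene)
Product: 3 1-[2-hydroxy-4-(3-methylbut-2-enyloxy)phenyl]ethan-1-one
Conditions: 2 (1.05 equiv), K2CO3 (1.2 equiv), acetone, reflux, 6 h
Reagents that add atoms: none
Why: In this Williamson ether synthesis (SN2) the 2-OH is hydrogen-bonded to the acetyl carbonyl and is far less acidic and nucleophilic than the free 4-OH, so a weak base and about one equivalent of the primary allylic bromide alkylate O-4 only, and no stereocentre is formed.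

**Step 2**
Reactants: 3 1-[2-hydroxy-4-(3-methylbut-2-enyloxy)phenyl]ethan-1-one; 4 3,4-dimethoxybenzaldehyde (veratraldehyde)
Product: 6 (E)-3-(3,4-dimethoxyphenyl)-1-[2-hydroxy-4-(3-methylbut-2-enyloxy)phenyl]prop-2-en-1-one, via racemic aldol adduct 5 (not isolated)
Conditions: 4 (1.1 equiv), 50% aq KOH (10 equiv), EtOH, 0 °C → rt, 24–48 h; then ice, 1 M HCl to pH 5, filter, recrystallise (EtOH)
Reagents that add atoms: none
Why: In this Claisen–Schmidt crossed aldol condensation only 3 can enolise and 4 is a non-enolisable aldehyde, so one cross product forms, E1cB dehydration of 5 erases its racemic carbinol centre to give the thermodynamically preferred conjugated E-enone, and the prenyl and methyl aryl ethers are inert to hydroxide and to the brief cold neutralisation.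

**Step 3**
Reactants: 6 (E)-3-(3,4-dimethoxyphenyl)-1-[2-hydroxy-4-(3-methylbut-2-enyloxy)phenyl]prop-2-en-1-one
Product: 8 2-(3,4-dimethoxyphenyl)-3-hydroxy-7-(3-methylbut-2-enyloxy)-4H-chromen-4-one, via trans-dihydroflavonol 7 (not isolated)
Conditions: 30% aq H2O2 (5 equiv), 2 M aq NaOH (5 equiv), MeOH (no nitrile co-solvent), 0 °C → rt, 4–16 h; then 1 M HCl to pH 5 at 0 °C, filter, recrystallise (MeOH)
Reagents that add atoms: hydrogen peroxide, OO
Why: In this Algar–Flynn–Oyamada reaction the 2'-phenoxide closes on the β-carbon while alkaline H2O2 oxygenates the α-carbon to give 7, a second equivalent of H2O2 dehydrogenates 7 to the aromatic flavonol and removes both transient stereocentres, the absence of a 6'-substituent favours flavonol over aurone, and the electron-rich prenyl alkene is not attacked by nucleophilic HOO⁻.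

## Compound list
1 | 2,4-dihydroxyacetophenone (resacetophenone) | CC(=O)c1ccc(O)cc1O | starting material
2 | prenyl bromide (1-bromo-3-methylbut-2-ene) | CC(C)=CCBr | starting material
3 | 1-[2-hydroxy-4-(3-methylbut-2-enyloxy)phenyl]ethan-1-one | CC(=O)c1ccc(OCC=C(C)C)cc1O | intermediate
4 | 3,4-dimethoxybenzaldehyde (veratraldehyde) | COc1ccc(C=O)cc1OC | starting material
5 | 3-(3,4-dimethoxyphenyl)-3-hydroxy-1-[2-hydroxy-4-(3-methylbut-2-enyloxy)phenyl]propan-1-one (racemic, not isolated) | COc1ccc(C(O)CC(=O)c2ccc(OCC=C(C)C)cc2O)cc1OC | intermediate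
6 | (E)-3-(3,4-dimethoxyphenyl)-1-[2-hydroxy-4-(3-methylbut-2-enyloxy)phenyl]prop-2-en-1-one | COc1ccc(/C=C/C(=O)c2ccc(OCC=C(C)C)cc2O)cc1OC | intermediate
7 | trans-2-(3,4-dimethoxyphenyl)-3-hydroxy-7-(3-methylbut-2-enyloxy)chroman-4-one (racemic, 2R,3R enantiomer drawn, not isolated) | COc1ccc([C@@H]2[C@@H](O)C(=O)c3ccc(OCC=C(C)C)cc3O2)cc1OC | intermediate
8 | 2-(3,4-dimethoxyphenyl)-3-hydroxy-7-(3-methylbut-2-enyloxy)-4H-chromen-4-one (CNP0167607.0, achiral) | COc1ccc(-c2oc3cc(OCC=C(C)C)ccc3c(=O)c2O)cc1OC | target

## Summary
Total step count: 3. Longest linear sequence: 3 (1 → 3 → 6 → 8).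

## Steps most likely to fail, with fallbacks

**Step 3 (oxidative cyclisation).**
- Risks: a modest yield, aurone or benzoic acid cleavage by-products, or a stall at 7.
- The fallback separates epoxidation from ring closure. It sets out from 3 and comes back to the route at 7.
- Ketone 3 is protected with MOMCl and NaH in DMF at 0 °C to give 1-[2-(methoxymethoxy)-4-(3-methylbut-2-enyloxy)phenyl]ethan-1-one F1.
- F1 is condensed with 4 (KOH, EtOH, rt) to give the (E)-2'-O-MOM chalcone F2.
- With no free phenol present, Weitz–Scheffer epoxidation (H2O2, NaOH, MeOH, rt) stops cleanly at the racemic trans-epoxy ketone F3.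
- Catalytic p-TsOH·H2O in MeOH at 40 °C removes the chelation-activated MOM group. The freed phenol then opens the benzylic epoxide carbon to give 7, which is now isolated.
- Compound 7 goes on to 8 under the second half of step 3 (NaOH with H2O2 or air, MeOH).

**Step 2 (aldol condensation).**
- Risks: slow conversion because the phenoxide of 3 deactivates the ketone, Cannizzaro loss of 4, and partial flavanone formation.
- The fallback reverses the order of events, so the condensation can be acid-catalysed before the acid-labile prenyl ether exists. It sets out from 1 and comes back to the route at 6.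
- Ketone 1 and aldehyde 4 are condensed in HCl-saturated EtOH (0 °C → rt) to give (E)-2',4'-dihydroxy-3,4-dimethoxychalcone F4.
- The unchelated 4'-OH of F4 is then alkylated selectively with 2 (K2CO3, acetone, reflux) to give 6.

**Step 1 (selective O-prenylation).**
- Risks: bis-O-alkylation or C-prenylation of the resorcinol ring by the ambident phenoxide.
- The fallback avoids a free phenoxide altogether. It sets out from 1 and comes back to the route at 3.
- A Mitsunobu etherification of 1 with 3-methylbut-2-en-1-ol (CC(C)=CCO), PPh3 and DIAD in THF (0 °C → rt) engages only the more acidic, unchelated 4-OH. It gives 3 directly without any new intermediate.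

## Further compounds
F1 | step 3 | 1-[2-(methoxymethoxy)-4-(3-methylbut-2-enyloxy)phenyl]ethan-1-one | CC(=O)c1ccc(OCC=C(C)C)cc1OCOC
F2 | step 3 | (E)-3-(3,4-dimethoxyphenyl)-1-[2-(methoxymethoxy)-4-(3-methylbut-2-enyloxy)phenyl]prop-2-en-1-one | COCOc1cc(OCC=C(C)C)ccc1C(=O)/C=C/c1ccc(OC)c(OC)c1
F3 | step 3 | trans-[3-(3,4-dimethoxyphenyl)oxiran-2-yl][2-(methoxymethoxy)-4-(3-methylbut-2-enyloxy)phenyl]methanone (racemic, one enantiomer drawn) | COCOc1cc(OCC=C(C)C)ccc1C(=O)[C@@H]1O[C@H]1c1ccc(OC)c(OC)c1
F4 | step 2 | (E)-1-(2,4-dihydroxyphenyl)-3-(3,4-dimethoxyphenyl)prop-2-en-1-one | COc1ccc(/C=C/C(=O)c2ccc(O)cc2O)cc1OC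
F0 | step 1 | none | none
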